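**Retrosynthetic overview**

1. Target 28: the last operations are O-debenzylation and desilylation of the protected dimer 26.
2. Ring C of the upper unit is disconnected at O1–C2: 26 comes from the (E)-2-(1,3-diarylallyl)phenol 24 by a vanadium-catalysed, O1-directed epoxidation of C2=C3, whose epoxide is opened at C2 by the same O1 (C3 is set from C4, C2 by inversion).
3. Enabling feature: the phenolic oxygen O1 on ring A of the upper unit lies five atoms from C2 and binds the oxidant, and C2 is benzylic to the 4-oxygenated ring B. The same O1 makes the doubly benzylic C4 an o-quinone methide carbon, so 24 comes from carbinol 22 and alkenylboronate 20 (C3–C4 bond, catalyst-controlled C4).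
4. 22 comes from the C6-lithiated lower flavan 15 and salicylaldehyde 17 (interflavanyl C4–C6 bond). 15 comes from 2'-hydroxychalcone 5 by reduction to a cinnamylphenol, Shi epoxidation and 6-endo closure (2,3-trans), inversion at C3, and benzylic hydroxylation at C4.
5. Order of ring formation: ring C of the lower unit (step 7), then ring C of the upper unit (step 16); all four benzene rings are bought.

Key step: step 16

Remark: the target is read as upper unit (2S,3R,4R), 2,3-trans-3,4-cis, and lower unit (2R,3R,4S), 2,3-cis-3,4-trans; in steps 6 and 15 the catalyst antipode named is the one expected from the accepted models, and both antipodes of each catalyst are accessible.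

**Route**

Step 1
Reactants: 1 1-(2,3,4-trihydroxyphenyl)ethanone
Product: 2 1-[3,4-bis(benzyloxy)-2-hydroxyphenyl]ethanone
Conditions: BnBr (2.1 equiv), K2CO3, acetone, reflux
Reagents that add atoms: benzyl bromide, BrCc1ccccc1
Why: Williamson etherification in which the 2-hydroxyl, hydrogen-bonded to the acetyl carbonyl, is the least nucleophilic and stays free.

Step 2
Reactants: 2 1-[3,4-bis(benzyloxy)-2-hydroxyphenyl]ethanone
Product: 3 1-[3,4-bis(benzyloxy)-5-bromo-2-hydroxyphenyl]ethanone
Conditions: N-bromosuccinimide, MeCN, 0 °C → rt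
Reagents that add atoms: N-bromosuccinimide, O=C1CCC(=O)N1Br
Why: Electrophilic aromatic bromination goes para to the free 2-hydroxyl and ortho to the 4-benzyloxy group (C5), the only doubly activated position, which becomes C6 of the lower unit.

Step 3
Reactants: 3 1-[3,4-bis(benzyloxy)-5-bromo-2-hydroxyphenyl]ethanone; 4 4-(benzyloxy)benzaldehyde
Product: 5 (E)-1-[3,4-bis(benzyloxy)-5-bromo-2-hydroxyphenyl]-3-[4-(benzyloxy)phenyl]prop-2-en-1-one
Conditions: KOH, EtOH–THF, rt
Reagents that add atoms: none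
Why: Claisen–Schmidt aldol condensation of the acetophenone with the non-enolisable aldehyde gives the thermodynamic (E)-2'-hydroxychalcone.

Step 4
Reactants: 5 (E)-2'-hydroxychalcone
Product: 7 2,3-bis(benzyloxy)-6-[(2E)-3-[4-(benzyloxy)phenyl]prop-2-en-1-yl]-4-bromophenol, via ethyl carbonate 6 (not isolated)
Conditions: ClCO2Et, Et3N, THF, 0 °C; then NaBH4, H2O, 0 °C → rt
Reagents that add atoms: none
Why: In this carbonate-assisted borohydride reduction the carbonate migrates to the new benzylic alkoxide and leaves, and hydride adds 1,4 to the vinylogous o-quinone methide at the benzylic carbon, which keeps the (E)-alkene conjugated with ring B.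

Step 5
Reactants: 7 (E)-cinnamylphenol
Product: 8 tert-butyl{2,3-bis(benzyloxy)-6-[(2E)-3-[4-(benzyloxy)phenyl]prop-2-en-1-yl]-4-bromophenoxy}dimethylsilane
Conditions: TBSCl, imidazole, DMF, rt
Reagents that add atoms: tert-butyldimethylsilyl chloride, CC(C)(C)[Si](C)(C)Cl
Why: Silylation protects the phenol from the oxidant of the next step.

Step 6
Reactants: 8 silyl ether of the cinnamylphenol
Product: 9 tert-butyl{2,3-bis(benzyloxy)-6-[[(2S,3S)-3-[4-(benzyloxy)phenyl]oxiran-2-yl]methyl]-4-bromophenoxy}dimethylsilane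
Conditions: L-fructose-derived Shi ketone (30 mol %), KHSO5 (as 2KHSO5·KHSO4·K2SO4), K2CO3, Bu4NHSO4, MeCN–CH2(OMe)2–aq. Na2B4O7 buffer, 0 °C; crude product used directly
Reagents that add atoms: potassium peroxymonosulfate, [K+].[O-]S(=O)(=O)OO
Why: Shi asymmetric epoxidation by the dioxirane of the L-fructose-derived ketone attacks the trans-alkene through the spiro transition state and gives the (2S,3S)-epoxide, the mirror image of the (R,R)-epoxides given by the D-fructose-derived catalyst.

Step 7
Reactants: 9 (2S,3S)-epoxide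
Product: 11 (2R,3S)-7,8-bis(benzyloxy)-2-[4-(benzyloxy)phenyl]-6-bromochroman-3-ol, via epoxy phenol 10 (not isolated)
Conditions: Bu4NF, AcOH, THF, 0 °C; then camphorsulfonic acid (10 mol %), CH2Cl2, 0 °C
Reagents that add atoms: none
Why: Fluoride frees the phenol, and acid-catalysed 6-endo-tet epoxide opening at the benzylic carbon with inversion closes ring C of the lower unit as the 2,3-trans flavan-3-ol (2R,3S).

Step 8
Reactants: 11 (2R,3S)-flavan-3-ol
Product: 12 (2R)-7,8-bis(benzyloxy)-2-[4-(benzyloxy)phenyl]-6-bromochroman-3-one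
Conditions: Dess–Martin periodinane, NaHCO3, CH2Cl2, 0 °C → rt; used at once
Reagents that add atoms: none
Why: Dess–Martin oxidation under buffered conditions gives the flavan-3-one without epimerising the adjacent C2.

Step 9
Reactants: 12 (2R)-flavan-3-one
Product: 13 (2R,3R)-7,8-bis(benzyloxy)-2-[4-(benzyloxy)phenyl]-6-bromochroman-3-ol
Conditions: LiBH(s-Bu)3 (L-Selectride), LiBr, THF, −78 °C
Reagents that add atoms: none
Why: The bulky hydride (Selectride reduction) attacks the ketone from the face opposite to the C2 aryl group, which places the new hydroxyl cis to the aryl and inverts C3 to the 2,3-cis alcohol (3R).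

Step 10
Reactants: 13 (2R,3R)-flavan-3-ol
Product: 14 (2R,3R,4S)-7,8-bis(benzyloxy)-2-[4-(benzyloxy)phenyl]-6-bromochromane-3,4-diol
Conditions: DDQ (1.5 equiv), CH2Cl2–H2O, rt
Reagents that add atoms: water, O
Why: DDQ abstracts hydride from C4, para to the 7-benzyloxy group and ortho to O1 (oxidative benzylic functionalisation), and water adds to the cation on the face opposite to the C2 aryl and C3 hydroxyl groups, which sets C4 as the 3,4-trans alcohol (4S).

Step 11
Reactants: 14 (2R,3R,4S)-flavan-3,4-diol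
Product: 15 (2R,3S,4S)-7,8-bis(benzyloxy)-2-[4-(benzyloxy)phenyl]-6-bromo-3,4-bis(tert-butyldimethylsilyloxy)chromane (same spatial arrangement as 14; the C3 descriptor changes with the silyl group)
Conditions: TBSOTf, 2,6-lutidine, CH2Cl2, −20 → 0 °C
Reagents that add atoms: tert-butyldimethylsilyl triflate, CC(C)(C)[Si](C)(C)OS(=O)(=O)C(F)(F)F
Why: Silylation of both secondary hydroxyls with the silyl triflate gives ethers that tolerate the organolithium and the later oxidation.

Step 12
Reactants: 16 2,3,4-trihydroxybenzaldehyde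
Product: 17 3,4-bis(benzyloxy)-2-hydroxybenzaldehyde
Conditions: BnBr (2.05 equiv), K2CO3, DMF, rt
Reagents that add atoms: benzyl bromide, BrCc1ccccc1
Why: Williamson etherification, again leaving the carbonyl-chelated 2-hydroxyl free.

Step 13
Reactants: 18 1-(benzyloxy)-4-ethynylbenzene
Product: 20 diethyl [(E)-2-[4-(benzyloxy)phenyl]ethenyl]boronate, via alkenylborane 19 (not isolated)
Conditions: (Ipc)2BH, THF, −25 → 0 °C; then CH3CHO (excess), 0 → 40 °C
Reagents that add atoms: diisopinocampheylborane, B(C1CC2CC(C1C)C2(C)C)C1CC2CC(C1C)C2(C)C; acetaldehyde, CC=O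
Why: Syn, anti-Markovnikov hydroboration of the terminal alkyne gives the (E)-alkenylborane, and acetaldehyde then displaces both isopinocampheyl groups as α-pinene to leave the diethyl boronate.

Step 14
Reactants: 15 bis-silylated 6-bromoflavan; 17 3,4-bis(benzyloxy)-2-hydroxybenzaldehyde
Product: 22 [3,4-bis(benzyloxy)-2-hydroxyphenyl][(2R,3S,4S)-7,8-bis(benzyloxy)-2-[4-(benzyloxy)phenyl]-3,4-bis(tert-butyldimethylsilyloxy)chroman-6-yl]methanol as both carbinol epimers, via aryllithium 21 (not isolated)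
Conditions: n-BuLi, THF, −78 °C; then sodium phenoxide of 17 (from NaH, THF, 0 °C), −78 → −20 °C; H2O; filtered through neutral Al2O3 and used crude
Reagents that add atoms: none
Why: Bromine–lithium exchange gives the C6 aryllithium, whose 1,2-addition to the aldehyde forms the bond between C6 of the lower unit and the future C4 of the upper unit; the carbinol configuration is not controlled and is erased in step 15.

Step 15
Reactants: 22 o-hydroxy diaryl carbinol (both epimers); 20 diethyl (E)-alkenylboronate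
Product: 24 2,3-bis(benzyloxy)-6-[(2E)-3-[4-(benzyloxy)phenyl]-1-[(2R,3S,4S)-7,8-bis(benzyloxy)-2-[4-(benzyloxy)phenyl]-3,4-bis(tert-butyldimethylsilyloxy)chroman-6-yl]prop-2-en-1-yl]phenol as a single epimer at C-1 of the propenyl chain (the future C4; configured as in the target), via o-quinone methide 23 (not isolated)
Conditions: 20 (1.5 equiv), (S)-3,3'-dibromo-1,1'-bi-2-naphthol (15 mol %), 4 Å molecular sieves, PhCF3, rt → 40 °C
Reagents that add atoms: none
Why: Chiral-biphenol-catalysed addition of an alkenylboronate to an o-quinone methide: both carbinol epimers lose water to the same planar o-quinone methide 23, and the boronate, held on O1 and on the biphenol, transfers the (E)-styryl group to one face of C4 with retention of the alkene geometry, so the mixture converges on one C4 configuration.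

Step 16
Reactants: 24 (E)-2-(1,3-diarylallyl)phenol
Product: 26 7,8,4'-tri-O-benzyl (each unit), 3,4-bis-O-(tert-butyldimethylsilyl) (lower unit) derivative of the target (upper 3-OH free), via epoxy phenol 25 (not isolated)
Conditions: VO(acac)2 (10 mol %), t-BuOOH (1.5 equiv, in decane), CH2Cl2, 0 °C → rt
Reagents that add atoms: tert-butyl hydroperoxide, CC(C)(C)OO
Why: VO(acac)2 is oxidised by t-BuOOH to a pentavalent vanadium alkylperoxide that binds the ring A phenoxide O1, transfers oxygen intramolecularly to C2=C3, and the resulting epoxide 25 is opened at C2 by the same O1, closing ring C of the upper unit. The closest known reaction type is the VO(acac)2/t-BuOOH epoxidation–cyclisation of 2-(alk-2-enyl)phenols to chroman-3-ols, itself an extension of the hydroxyl-directed vanadium epoxidation of homoallylic alcohols. The ring closes by an anti 6-endo-tet epoxide opening, preferred over 5-exo attack at C3 because C2 is benzylic to the para-benzyloxyphenyl ring B while C3 is flanked by the diaryl-substituted C4. C3 is set by 1,2-induction from C4: with C4–H in the plane of ring A on the O1 side (least strain against the ortho oxygen) the styryl group points away from ring A, the lower-unit aryl is anti to the vanadium-bound peroxide, and oxygen enters the face that gives the 3,4-cis relationship (3R). C2 is set by inversion in the opening of the trans-epoxide, which gives the 2,3-trans ring (2S), and an ion-pair pathway would close through the same chair with O3 anti to the incoming O1. The selectivity needed is alkene epoxidation ahead of oxidation of the electron-rich phenol and arenes, which the intramolecular O1-directed delivery to an electron-rich styrene should secure, and no acid is added, so the silylated benzylic C4 oxygen of the lower unit is not ionised.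

Step 17
Reactants: 26 hexa-O-benzyl bis-O-silyl dimer
Product: 27 3,4-bis-O-(tert-butyldimethylsilyl) ether (lower unit) of the target
Conditions: H2 (1 atm), Pd(OH)2/C, THF–MeOH, rt
Reagents that add atoms: none
Why: Hydrogenolysis of the six aryl benzyl ethers over Pd(OH)2/C, carried out while the benzylic C4 oxygen of the lower unit is still a bulky silyl ether that resists C–O hydrogenolysis.

Step 18
Reactants: 27 bis-O-silyl hexaphenol
Product: 28 target
Conditions: HF·pyridine, pyridine, THF, 0 °C → rt, under argon; Sephadex LH-20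
Reagents that add atoms: none
Why: Fluoride-mediated desilylation under pyridine-buffered conditions frees the 3- and 4-hydroxyls of the lower unit without ionising the benzylic C4 position.

**Compound list**

1 | 1-(2,3,4-trihydroxyphenyl)ethanone (gallacetophenone) | CC(=O)c1ccc(O)c(O)c1O | starting material
2 | 1-[3,4-bis(benzyloxy)-2-hydroxyphenyl]ethanone | CC(=O)c1ccc(OCc2ccccc2)c(OCc2ccccc2)c1O | intermediate
3 | 1-[3,4-bis(benzyloxy)-5-bromo-2-hydroxyphenyl]ethanone | CC(=O)c1cc(Br)c(OCc2ccccc2)c(OCc2ccccc2)c1O | intermediate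
4 | 4-(benzyloxy)benzaldehyde | O=Cc1ccc(OCc2ccccc2)cc1 | starting material
5 | (E)-1-[3,4-bis(benzyloxy)-5-bromo-2-hydroxyphenyl]-3-[4-(benzyloxy)phenyl]prop-2-en-1-one | O=C(/C=C/c1ccc(OCc2ccccc2)cc1)c1cc(Br)c(OCc2ccccc2)c(OCc2ccccc2)c1O | intermediate
6 | aryl ethyl carbonate of chalcone 5 | CCOC(=O)Oc1c(C(=O)/C=C/c2ccc(OCc3ccccc3)cc2)cc(Br)c(OCc2ccccc2)c1OCc1ccccc1 | intermediate (not isolated)
7 | 2,3-bis(benzyloxy)-6-[(2E)-3-[4-(benzyloxy)phenyl]prop-2-en-1-yl]-4-bromophenol | Oc1c(C/C=C/c2ccc(OCc3ccccc3)cc2)cc(Br)c(OCc2ccccc2)c1OCc1ccccc1 | intermediate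
8 | tert-butyldimethylsilyl ether of 7 | CC(C)(C)[Si](C)(C)Oc1c(C/C=C/c2ccc(OCc3ccccc3)cc2)cc(Br)c(OCc2ccccc2)c1OCc1ccccc1 | intermediate
9 | silyl ether of the (2S,3S)-trans-epoxide of 7 | CC(C)(C)[Si](C)(C)Oc1c(C[C@@H]2O[C@H]2c2ccc(OCc3ccccc3)cc2)cc(Br)c(OCc2ccccc2)c1OCc1ccccc1 | intermediate
10 | 2,3-bis(benzyloxy)-6-[[(2S,3S)-3-[4-(benzyloxy)phenyl]oxiran-2-yl]methyl]-4-bromophenol | Oc1c(C[C@@H]2O[C@H]2c2ccc(OCc3ccccc3)cc2)cc(Br)c(OCc2ccccc2)c1OCc1ccccc1 | intermediate (not isolated)
11 | (2R,3S)-7,8-bis(benzyloxy)-2-[4-(benzyloxy)phenyl]-6-bromochroman-3-ol (2,3-trans) | O(Cc1ccccc1)c1ccc([C@H]2Oc3c(cc(Br)c(OCc4ccccc4)c3OCc3ccccc3)C[C@@H]2O)cc1 | intermediate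
12 | (2R)-7,8-bis(benzyloxy)-2-[4-(benzyloxy)phenyl]-6-bromochroman-3-one | O(Cc1ccccc1)c1ccc([C@H]2Oc3c(cc(Br)c(OCc4ccccc4)c3OCc3ccccc3)CC2=O)cc1 | intermediate
13 | (2R,3R)-7,8-bis(benzyloxy)-2-[4-(benzyloxy)phenyl]-6-bromochroman-3-ol (2,3-cis) | O(Cc1ccccc1)c1ccc([C@H]2Oc3c(cc(Br)c(OCc4ccccc4)c3OCc3ccccc3)C[C@H]2O)cc1 | intermediate
14 | (2R,3R,4S)-7,8-bis(benzyloxy)-2-[4-(benzyloxy)phenyl]-6-bromochromane-3,4-diol (2,3-cis-3,4-trans) | O(Cc1ccccc1)c1ccc([C@H]2Oc3c(cc(Br)c(OCc4ccccc4)c3OCc3ccccc3)[C@H](O)[C@H]2O)cc1 | intermediate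
15 | (2R,3S,4S)-7,8-bis(benzyloxy)-2-[4-(benzyloxy)phenyl]-6-bromo-3,4-bis(tert-butyldimethylsilyloxy)chromane | O(Cc1ccccc1)c1ccc([C@H]2Oc3c(cc(Br)c(OCc4ccccc4)c3OCc3ccccc3)[C@H](O[Si](C)(C)C(C)(C)C)[C@H]2O[Si](C)(C)C(C)(C)C)cc1 | intermediate
16 | 2,3,4-trihydroxybenzaldehyde | O=Cc1ccc(O)c(O)c1O | starting material
17 | 3,4-bis(benzyloxy)-2-hydroxybenzaldehyde | O=Cc1ccc(OCc2ccccc2)c(OCc2ccccc2)c1O | intermediate
18 | 1-(benzyloxy)-4-ethynylbenzene | C#Cc1ccc(OCc2ccccc2)cc1 | starting material
19 | [(E)-2-[4-(benzyloxy)phenyl]ethenyl]bis(isopinocampheyl)borane | B(/C=C/c1ccc(OCc2ccccc2)cc1)(C1CC2CC(C1C)C2(C)C)C1CC2CC(C1C)C2(C)C | intermediate (not isolated)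
20 | diethyl [(E)-2-[4-(benzyloxy)phenyl]ethenyl]boronate | CCOB(OCC)/C=C/c1ccc(OCc2ccccc2)cc1 | intermediate
21 | C6-lithio derivative of 15 | O(Cc1ccccc1)c1ccc([C@H]2Oc3c(cc([Li])c(OCc4ccccc4)c3OCc3ccccc3)[C@H](O[Si](C)(C)C(C)(C)C)[C@H]2O[Si](C)(C)C(C)(C)C)cc1 | intermediate (not isolated)
22 | [3,4-bis(benzyloxy)-2-hydroxyphenyl](lower flavan-6-yl)methanol, both carbinol epimers; lower flavan as in 15 | O(Cc1ccccc1)c1ccc([C@H]2Oc3c(cc(C(O)c4ccc(OCc5ccccc5)c(OCc5ccccc5)c4O)c(OCc4ccccc4)c3OCc3ccccc3)[C@H](O[Si](C)(C)C(C)(C)C)[C@H]2O[Si](C)(C)C(C)(C)C)cc1 | intermediate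
23 | o-quinone methide from 22 (6-arylmethylidene-2,3-bis(benzyloxy)cyclohexa-2,4-dienone) | O(Cc1ccccc1)c1ccc([C@H]2Oc3c(cc(C=C4C=CC(OCc5ccccc5)=C(OCc5ccccc5)C4=O)c(OCc4ccccc4)c3OCc3ccccc3)[C@H](O[Si](C)(C)C(C)(C)C)[C@H]2O[Si](C)(C)C(C)(C)C)cc1 | intermediate (not isolated)
24 | 2,3-bis(benzyloxy)-6-[(2E)-3-[4-(benzyloxy)phenyl]-1-(lower flavan-6-yl)prop-2-en-1-yl]phenol, C-1 of the chain configured as C4 of the target | O(Cc1ccccc1)c1ccc([C@H]2Oc3c(cc([C@@H](/C=C/c4ccc(OCc5ccccc5)cc4)c4ccc(OCc5ccccc5)c(OCc5ccccc5)c4O)c(OCc4ccccc4)c3OCc3ccccc3)[C@H](O[Si](C)(C)C(C)(C)C)[C@H]2O[Si](C)(C)C(C)(C)C)cc1 | intermediate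
25 | (2R,3R)-trans-epoxide of 24 (oxirane C3 bears the 4-benzyloxyphenyl group), phenol free | O(Cc1ccccc1)c1ccc([C@H]2Oc3c(cc([C@@H]([C@H]4O[C@@H]4c4ccc(OCc5ccccc5)cc4)c4ccc(OCc5ccccc5)c(OCc5ccccc5)c4O)c(OCc4ccccc4)c3OCc3ccccc3)[C@H](O[Si](C)(C)C(C)(C)C)[C@H]2O[Si](C)(C)C(C)(C)C)cc1 | intermediate (not isolated)
26 | 7,8,4'-tri-O-benzyl (each unit), 3,4-bis-O-(tert-butyldimethylsilyl) (lower unit) derivative of the target; upper ring C (2S,3R), 2,3-trans-3,4-cis | O(Cc1ccccc1)c1ccc([C@H]2Oc3c(cc([C@@H]4c5ccc(OCc6ccccc6)c(OCc6ccccc6)c5O[C@@H](c5ccc(OCc6ccccc6)cc5)[C@@H]4O)c(OCc4ccccc4)c3OCc3ccccc3)[C@H](O[Si](C)(C)C(C)(C)C)[C@H]2O[Si](C)(C)C(C)(C)C)cc1 | intermediate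
27 | 3,4-bis-O-(tert-butyldimethylsilyl) ether (lower unit) of the target | Oc1ccc([C@H]2Oc3c(cc([C@@H]4c5ccc(O)c(O)c5O[C@@H](c5ccc(O)cc5)[C@@H]4O)c(O)c3O)[C@H](O[Si](C)(C)C(C)(C)C)[C@H]2O[Si](C)(C)C(C)(C)C)cc1 | intermediate
28 | (2R,3R,4S)-6-[(2S,3R,4R)-3,7,8-trihydroxy-2-(4-hydroxyphenyl)chroman-4-yl]-2-(4-hydroxyphenyl)chromane-3,4,7,8-tetrol | Oc1ccc([C@H]2Oc3c(cc([C@@H]4c5ccc(O)c(O)c5O[C@@H](c5ccc(O)cc5)[C@@H]4O)c(O)c3O)[C@H](O)[C@H]2O)cc1 | target

**Step count and risks**

Total step count: 18. Longest linear sequence: 16 steps (steps 1–11 and 14–18); steps 12 and 13 make the two side fragments.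

The three steps most likely to fail:

Step 16 (key step). The process at risk is oxidation of the electron-rich ring A phenol by the vanadium peroxide, or weak transmission of the C4 configuration to the alkene face (poor facial selectivity). The fallback is reagent-controlled and uses known chemistry. It sets out from 24: the phenol is silylated (TBSCl, imidazole, DMF) to the aryl silyl ether of 24, F1. The alkene is then epoxidised with the D-fructose-derived Shi ketone and KHSO5, so that the catalyst and not C4 chooses the face, to give the silyl-protected (2R,3R)-epoxide F2. Buffered fluoride (Bu4NF/AcOH, THF, 0 °C, which cleaves the aryl silyl ether much faster than the two hindered alkyl silyl ethers) followed by catalytic camphorsulfonic acid closes ring C through 25. The route is rejoined at 26.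

Step 15. The process at risk is poor face control by the biphenol catalyst on the hindered diaryl o-quinone methide, or self-condensation of the o-quinone methide before boron transfer. The fallback gives up catalyst control. It sets out from 22: the same boronate 20 is added in the presence of achiral 2,2'-biphenol, with slow addition of 22 to keep the o-quinone methide dilute. Because the lower unit is a single enantiomer, the product is a pair of diastereomers, 24 and the C4 epimer of 24, F3, which are separated by chromatography. The route is rejoined at 24.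

Step 18. The process at risk is ionisation at the benzylic C4 of the lower unit by the acidic fluoride source once the 7-hydroxyl is free (self-condensation), or incomplete cleavage of the two flanking axial silyl ethers. The fallback reverses the order of the last two operations. It sets out from 26: both silyl groups are removed first with Bu4NF in THF while all phenols are still benzylated, to give the hexa-O-benzyl triol F4. The six benzyl ethers are then hydrogenolysed (H2, Pd(OH)2/C, EtOAc–MeOH, NaHCO3, short contact time to spare the benzylic C4–OH). The route is rejoined at 28.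

Further compounds
F1 | step 16 | tert-butyldimethylsilyl ether of the phenol of 24 | O(Cc1ccccc1)c1ccc([C@H]2Oc3c(cc([C@@H](/C=C/c4ccc(OCc5ccccc5)cc4)c4ccc(OCc5ccccc5)c(OCc5ccccc5)c4O[Si](C)(C)C(C)(C)C)c(OCc4ccccc4)c3OCc3ccccc3)[C@H](O[Si](C)(C)C(C)(C)C)[C@H]2O[Si](C)(C)C(C)(C)C)cc1
F2 | step 16 | (2R,3R)-trans-epoxide of F1 (aryl silyl ether of 25) | O(Cc1ccccc1)c1ccc([C@H]2Oc3c(cc([C@@H]([C@H]4O[C@@H]4c4ccc(OCc5ccccc5)cc4)c4ccc(OCc5ccccc5)c(OCc5ccccc5)c4O[Si](C)(C)C(C)(C)C)c(OCc4ccccc4)c3OCc3ccccc3)[C@H](O[Si](C)(C)C(C)(C)C)[C@H]2O[Si](C)(C)C(C)(C)C)cc1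
F3 | step 15 | epimer of 24 at C-1 of the propenyl chain (future C4) | O(Cc1ccccc1)c1ccc([C@H]2Oc3c(cc([C@H](/C=C/c4ccc(OCc5ccccc5)cc4)c4ccc(OCc5ccccc5)c(OCc5ccccc5)c4O)c(OCc4ccccc4)c3OCc3ccccc3)[C@H](O[Si](C)(C)C(C)(C)C)[C@H]2O[Si](C)(C)C(C)(C)C)cc1
F4 | step 18 | 7,8,4'-tri-O-benzyl (each unit) derivative of the target (three free alcohols) | O(Cc1ccccc1)c1ccc([C@H]2Oc3c(cc([C@@H]4c5ccc(OCc6ccccc6)c(OCc6ccccc6)c5O[C@@H](c5ccc(OCc6ccccc6)cc5)[C@@H]4O)c(OCc4ccccc4)c3OCc3ccccc3)[C@H](O)[C@H]2O)cc1
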